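The route rests on opening the 2,2-dimethyl-2H-pyran ring at two bonds, C3=C4 and O1–C2, which leaves a hexasubstituted salicylaldehyde (formyl carbon = C4 on C4a, phenol oxygen = O1 on C8a) and a 2-methylprop-1-enyl donor. An amine-catalysed Petasis condensation with the alkenylboronic acid joins C4 to C3, and the resulting ortho-quinone methide closes O1–C2 by oxa-6π electrocyclisation, all in the last step and on the unprotected triphenol. The step exploits the ortho relation of O1 and C4 on the benzene ring and the gem-dimethyl carbon C2. The aldehyde comes in four steps from an orsellinate: lateral benzylation, Vilsmeier formylation, demethylation, C-prenylation between the two phenols.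

Key step: step 5

Remark: methyl 2,4-dimethoxy-6-methylbenzoate (1) is taken as a catalogue compound (otherwise one O-methylation from methyl orsellinate).

Step 1
Reactants: 1 methyl 2,4-dimethoxy-6-methylbenzoate; 2 4-methoxybenzyl chloride
Product: 3 methyl 2,4-dimethoxy-6-[2-(4-methoxyphenyl)ethyl]benzoate
Conditions: LiN(iPr)2 (LDA, 1.2 equiv), THF, −78 °C; then 2 (1.2 equiv), −78 → 0 °C; aq NH4Cl
Reagents that add atoms: none
Why: Lateral lithiation–alkylation of an ortho-toluate, in which the ester-stabilised benzylic anion displaces chloride from the benzylic chloride (SN2), should give the bibenzyl without forming a stereocentre.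

Step 2
Reactants: 3 methyl 2,4-dimethoxy-6-[2-(4-methoxyphenyl)ethyl]benzoate
Product: 4 methyl 3-formyl-4,6-dimethoxy-2-[2-(4-methoxyphenyl)ethyl]benzoate
Conditions: POCl3 (3 equiv), DMF, 0 → 80 °C; then aq NaOAc, rt
Reagents that add atoms: N,N-dimethylformamide, CN(C)C=O (formyl carbon); water, O (formyl oxygen, on hydrolysis of the iminium salt)
Why: Vilsmeier–Haack formylation should take place at C5 of 3, the only carbon para to one methoxy group and ortho to the other, because the carbon between the two methoxy groups is shielded and the mono-alkoxy side ring is too weakly activated for the chloroiminium ion.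

Step 3
Reactants: 4 methyl 3-formyl-4,6-dimethoxy-2-[2-(4-methoxyphenyl)ethyl]benzoate
Product: 5 methyl 3-formyl-4,6-dihydroxy-2-[2-(4-hydroxyphenyl)ethyl]benzoate
Conditions: BBr3 (6 equiv), CH2Cl2, −78 °C → rt; ice/H2O
Reagents that add atoms: none
Why: BBr3 cleavage of aryl methyl ethers (boron complexation, then bromide attack at methyl) should free all three phenols, the two carbonyl-chelated ethers first, while the hindered methyl ester and the aldehyde are kept by not exceeding room temperature.

Step 4
Reactants: 5 methyl 3-formyl-4,6-dihydroxy-2-[2-(4-hydroxyphenyl)ethyl]benzoate; 6 prenyl bromide (1-bromo-3-methylbut-2-ene)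
Product: 7 methyl 3-formyl-4,6-dihydroxy-2-[2-(4-hydroxyphenyl)ethyl]-5-(3-methylbut-2-en-1-yl)benzoate
Conditions: KOH (2.1 equiv, 10% aq), 6 (1.2 equiv), 0 °C → rt; then dilute HCl
Reagents that add atoms: none
Why: Phenoxide C-alkylation (aqueous-KOH C-prenylation of an acylresorcinol) should occur at C5, the only free ring carbon and the one flanked by both phenoxide oxygens, while the less acidic side-ring phenol stays largely protonated with two equivalents of base.

Step 5
Reactants: 7 methyl 3-formyl-4,6-dihydroxy-2-[2-(4-hydroxyphenyl)ethyl]-5-(3-methylbut-2-en-1-yl)benzoate; 8 (2-methylprop-1-en-1-yl)boronic acid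
Product: 11 methyl 7-hydroxy-5-[2-(4-hydroxyphenyl)ethyl]-2,2-dimethyl-8-(3-methylbut-2-en-1-yl)-2H-chromene-6-carboxylate (the target), via Petasis allylic amine 9 (not isolated), via ortho-quinone methide 10 (not isolated)
Conditions: 8 (2 equiv), Bn2NH (0.4 equiv), 1,4-dioxane, 90 °C, Ar
Reagents that add atoms: none
Why: The amine condenses with the formyl group to an ortho-hydroxybenzyl iminium ion, the neighbouring phenol oxygen (C4–OH of 7) binds 8 as a tetracoordinate boronate, and the 2-methylprop-1-enyl group migrates from boron by its boron-bearing carbon to the iminium carbon (Petasis borono-Mannich step, first bond) to give allylic amine 9. At 90 °C this ortho/para-hydroxybenzylic amine expels dibenzylamine, which re-enters the cycle, to give ortho-quinone methide 10, a 1-oxatriene ending in the dimethyl-substituted carbon, and 10 closes to the aromatic 2H-chromene by forming the O–C(CH3)2 bond (second bond). The closest known reaction is the amine-catalysed condensation of salicylaldehydes with alkenylboronic acids to 2H-chromenes. The pyran ring is closed by a thermal disrotatory oxa-6π electrocyclisation of the (Z)-quinone methide, driven by re-aromatisation, and the E and Z isomers of 10 can interconvert by reversible amine addition. No stereocentre remains, because the aminated carbon of 9 becomes sp2 and C2 carries two methyl groups. The step needs ipso transfer from boron, so that the dimethyl carbon ends on oxygen, and closure onto one phenol only; the boronate tether secures the first and the substitution pattern the second, since only the C4 hydroxyl is ortho to the formyl group while the C6 hydroxyl is para to it and hydrogen-bonded to the ester, and the hindered ester, the prenyl alkene and the remote phenol are inert to amine and boronic acid.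

Compound list
1 | methyl 2,4-dimethoxy-6-methylbenzoate | COC(=O)c1c(C)cc(OC)cc1OC | starting material
2 | 4-methoxybenzyl chloride (1-(chloromethyl)-4-methoxybenzene) | COc1ccc(CCl)cc1 | starting material
3 | methyl 2,4-dimethoxy-6-[2-(4-methoxyphenyl)ethyl]benzoate | COC(=O)c1c(OC)cc(OC)cc1CCc1ccc(OC)cc1 | intermediate
4 | methyl 3-formyl-4,6-dimethoxy-2-[2-(4-methoxyphenyl)ethyl]benzoate | COC(=O)c1c(OC)cc(OC)c(C=O)c1CCc1ccc(OC)cc1 | intermediate
5 | methyl 3-formyl-4,6-dihydroxy-2-[2-(4-hydroxyphenyl)ethyl]benzoate | COC(=O)c1c(O)cc(O)c(C=O)c1CCc1ccc(O)cc1 | intermediate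
6 | prenyl bromide (1-bromo-3-methylbut-2-ene) | CC(C)=CCBr | starting material
7 | methyl 3-formyl-4,6-dihydroxy-2-[2-(4-hydroxyphenyl)ethyl]-5-(3-methylbut-2-en-1-yl)benzoate | COC(=O)c1c(O)c(CC=C(C)C)c(O)c(C=O)c1CCc1ccc(O)cc1 | intermediate
8 | (2-methylprop-1-en-1-yl)boronic acid | CC(C)=CB(O)O | starting material
9 | methyl 3-[1-(dibenzylamino)-3-methylbut-2-en-1-yl]-4,6-dihydroxy-2-[2-(4-hydroxyphenyl)ethyl]-5-(3-methylbut-2-en-1-yl)benzoate (racemic Petasis allylic amine) | COC(=O)c1c(O)c(CC=C(C)C)c(O)c(C(C=C(C)C)N(Cc2ccccc2)Cc2ccccc2)c1CCc1ccc(O)cc1 | intermediate (not isolated)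
10 | methyl (5Z)-2-hydroxy-6-[2-(4-hydroxyphenyl)ethyl]-3-(3-methylbut-2-en-1-yl)-5-(3-methylbut-2-en-1-ylidene)-4-oxocyclohexa-2,6-diene-1-carboxylate (ortho-quinone methide; the exocyclic alkenyl group is syn to the ring carbonyl) | O=C1C(CC=C(C)C)=C(O)C(C(=O)OC)=C(CCc2ccc(O)cc2)/C1=C/C=C(C)C | intermediate (not isolated)
11 | methyl 7-hydroxy-5-[2-(4-hydroxyphenyl)ethyl]-2,2-dimethyl-8-(3-methylbut-2-en-1-yl)-2H-chromene-6-carboxylate (no stereocentre) | COC(=O)c1c(O)c(CC=C(C)C)c2c(c1CCc1ccc(O)cc1)C=CC(C)(C)O2 | target

Total step count: 5. Longest linear sequence: 5 steps (1 → 3 → 4 → 5 → 7 → 11).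

Steps most likely to fail

Step 4 (C-prenylation). O-alkylation at either chelated phenol or at the side-ring phenol, or a second alkylation at the same carbon, may compete with the desired C-alkylation. The fallback sets out from 5 and replaces the ambident-anion alkylation by halogenation and cross-coupling. Iodination under pH control (I2, NaHCO3, THF/H2O, 0 °C), where only the acylresorcinol is ionised, should give methyl 3-formyl-4,6-dihydroxy-2-[2-(4-hydroxyphenyl)ethyl]-5-iodobenzoate F1. Stille coupling of F1 with tributyl(3-methylbut-2-en-1-yl)stannane (Pd(PPh3)4, DMF, 80 °C) should deliver the linear prenyl group and come back to the route at 7.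

Step 5 (key step). Iminium formation may be slow at the doubly ortho-substituted, electron-rich aldehyde, and 8 may protodeboronate before transfer. The fallback sets out from 7 and makes the two bonds in two separate operations. Excess 2-methylprop-1-enylmagnesium bromide (THF, 0 °C; the phenols are taken up as magnesium phenoxides and the hindered ester is left) should give the allylic alcohol methyl 4,6-dihydroxy-3-(1-hydroxy-3-methylbut-2-en-1-yl)-2-[2-(4-hydroxyphenyl)ethyl]-5-(3-methylbut-2-en-1-yl)benzoate F2. Mild acid (pyridinium p-toluenesulfonate, toluene, 60 °C) should dehydrate F2 through quinone methide 10 and 6π closure, coming back to the route at 11.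

Step 3 (demethylation). The unactivated side-ring methyl ether needs the most forcing conditions, so the methyl ester may be lost or the cleavage may stop short. The fallback sets out from 1 and changes the protecting group so that a milder Lewis acid suffices. Lateral alkylation of 1 with 4-(benzyloxy)benzyl chloride (LiN(iPr)2, THF, −78 °C) should give methyl 2-{2-[4-(benzyloxy)phenyl]ethyl}-4,6-dimethoxybenzoate F3. Vilsmeier formylation as in step 2 should give methyl 2-{2-[4-(benzyloxy)phenyl]ethyl}-3-formyl-4,6-dimethoxybenzoate F4. BCl3 with pentamethylbenzene (CH2Cl2, −78 → 0 °C) should then cleave only the two carbonyl-chelated methyl ethers and the benzyl ether of F4, coming back to the route at 5.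

Further compounds
F1 | step 4 | methyl 3-formyl-4,6-dihydroxy-2-[2-(4-hydroxyphenyl)ethyl]-5-iodobenzoate | COC(=O)c1c(O)c(I)c(O)c(C=O)c1CCc1ccc(O)cc1
F2 | step 5 | methyl 4,6-dihydroxy-3-(1-hydroxy-3-methylbut-2-en-1-yl)-2-[2-(4-hydroxyphenyl)ethyl]-5-(3-methylbut-2-en-1-yl)benzoate (racemic) | COC(=O)c1c(O)c(CC=C(C)C)c(O)c(C(O)C=C(C)C)c1CCc1ccc(O)cc1
F3 | step 3 | methyl 2-{2-[4-(benzyloxy)phenyl]ethyl}-4,6-dimethoxybenzoate | COC(=O)c1c(OC)cc(OC)cc1CCc1ccc(OCc2ccccc2)cc1
F4 | step 3 | methyl 2-{2-[4-(benzyloxy)phenyl]ethyl}-3-formyl-4,6-dimethoxybenzoate | COC(=O)c1c(OC)cc(OC)c(C=O)c1CCc1ccc(OCc2ccccc2)cc1
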